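**Plan**

- Retrosynthesis: the cyclohexa-2,5-dienone is cut at C1–C6 and C4–C5. This removes C5(OMe)=C6H as methoxyacetylene and leaves an (S)-4-alkenyl-4-methoxy-2-propenylcyclobut-2-enone, whose acyl–C4 bond is a temporary ring bond that the target does not contain.
- Enabling feature: in the six-membered ring the carbonyl C1 and the fully substituted C4 (OMe, alkenyl, no H) are joined on one side by the C2=C3 alkene and on the other by exactly an ynol-ether C=C. Alkyne insertion into the four-membered C1–C2=C3–C4 ring therefore gives the ring directly, and it cannot aromatise.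
- The cyclobutenone is cut back to squaric acid: C4–alkenyl bond (alkenyllithium + alkoxy-cyclobutenedione), C–propenyl bond (propenyllithium + squarate diester). The ring alkoxy group is removed by a reductive 1,3-carbonyl transposition.
- Forward order: four-membered ring from squaric acid, C4 built by addition/O-methylation, transposition, then the six-membered ring by nickel-catalysed two-carbon ring expansion.
- Stereochemistry: C4 is set in the alkenyllithium addition as a pair of menthyl diastereomers, and the (4S) epimer is separated; the menthyloxy group serves as auxiliary and as leaving group. C4 is carried into the target with retention in the ring expansion. The two (E)-alkenes come from retentive halogen–lithium exchange and syn hydrozirconation.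

Key step: step 8

Assumption: the two C4 epimers formed in step 5 are separable on silica gel and the (4S) epimer is identified (X-ray or chiroptical correlation) before it is carried on; the route does not depend on which epimer the menthyloxy group favours.

"Menthyloxy" below means (1R,2S,5R)-2-isopropyl-5-methylcyclohexyloxy.

**Step 1**
Reactants: 1 squaric acid (3,4-dihydroxycyclobut-3-ene-1,2-dione); 2 (−)-menthol
Product: 3 3,4-bis[(1R,2S,5R)-menthyloxy]cyclobut-3-ene-1,2-dione
Conditions: 2 (2.5 equiv), toluene, reflux, Dean–Stark trap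
Reagents that add atoms: none
Why: Azeotropic esterification of the vinylogous diacid (the way simple dialkyl squarates are made); the alcohol oxygen attacks the ring carbon, so the menthyl stereocentres are untouched.

**Step 2**
Reactants: 3 di-menthyl squarate; 4 (E)-1-bromoprop-1-ene
Product: 7 3-[(1R,2S,5R)-menthyloxy]-4-[(E)-prop-1-enyl]cyclobut-3-ene-1,2-dione, via (E)-prop-1-enyllithium 5 (not isolated), via lithium alkoxide of the squarate adduct 6 (not isolated)
Conditions: 4, t-BuLi (2 equiv), Et2O, −78 °C; 3, THF, −78 °C; then 12 M HCl, CH2Cl2, 0 °C to rt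
Reagents that add atoms: water, SMILES O (supplies the oxygen of the new carbonyl)
Why: Bromine–lithium exchange with retention gives the (E)-alkenyllithium, which adds 1,2 to one squarate carbonyl; acid ionises the tertiary carbinol to an alkoxy-stabilised cyclobutenyl cation that is hydrolysed with loss of one menthol to the 3-alkoxy-4-alkenyl-1,2-dione (standard squarate addition/hydrolysis sequence).

**Step 3**
Reactants: 8 4-ethynyl-1,2-dimethoxybenzene
Product: 10 1,2-dimethoxy-4-(prop-1-yn-1-yl)benzene, via lithium arylacetylide 9 (not isolated)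
Conditions: n-BuLi, THF, −78 °C; MeI, −78 °C to rt
Reagents that add atoms: iodomethane, SMILES CI
Why: Deprotonation of the terminal alkyne and SN2 methylation of the lithium acetylide.

**Step 4**
Reactants: 10 1,2-dimethoxy-4-(prop-1-yn-1-yl)benzene
Product: 12 4-[(E)-2-iodoprop-1-enyl]-1,2-dimethoxybenzene, via alkenylzirconocene chloride 11 (not isolated)
Conditions: Cp2Zr(H)Cl (1.5 equiv), THF, rt to 40 °C; then I2, 0 °C
Reagents that add atoms: iodine, SMILES II
Why: Hydrozirconation with Cp2Zr(H)Cl is a syn addition that should place zirconium on the less hindered, methyl-bearing carbon (excess hydride equilibrates the regioisomers), and iodinolysis with retention fixes the trisubstituted (E)-alkene.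

**Step 5**
Reactants: 12 alkenyl iodide; 7 menthyloxy cyclobutenedione
Product: 15 (4S)-4-[(E)-1-(3,4-dimethoxyphenyl)prop-1-en-2-yl]-4-methoxy-3-[(1R,2S,5R)-menthyloxy]-2-[(E)-prop-1-enyl]cyclobut-2-en-1-one, via alkenyllithium 13 (not isolated), via lithium alkoxide of the dione adduct 14 (not isolated)
Conditions: 12, t-BuLi (2 equiv), Et2O, −78 °C; added to 7, THF, −78 °C; MeOTf, −78 to 0 °C; silica gel chromatography (separation of the C4 epimers)
Reagents that add atoms: methyl trifluoromethanesulfonate, SMILES COS(=O)(=O)C(F)(F)F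
Why: Iodine–lithium exchange with retention is followed by regioselective 1,2-addition to the ketone carbonyl next to the alkoxy-bearing carbon (the other carbonyl is a deactivated vinylogous ester) and O-methylation of the alkoxide in situ; the new C4 stereocentre forms as two menthyl diastereomers, of which the (4S) epimer is isolated by chromatography, any facial bias from the neighbouring menthyloxy group being a bonus.

**Step 6**
Reactants: 15 (4S)-menthyloxy cyclobutenone
Product: 17 (4S)-4-[(E)-1-(3,4-dimethoxyphenyl)prop-1-en-2-yl]-4-methoxy-2-[(E)-prop-1-enyl]cyclobut-2-en-1-one, via allylic alcohol 16 (not isolated)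
Conditions: i-Bu2AlH (1.2 equiv), CH2Cl2, −78 °C; then 1 M HCl, THF, 0 °C
Reagents that add atoms: water, SMILES O (supplies the oxygen of the new carbonyl)
Why: Stork–Danheiser 1,3-carbonyl transposition: 1,2-reduction of the vinylogous ester and mild acid hydrolysis of the 3-alkoxy allylic alcohol move the carbonyl to the former enol-ether carbon, put H next to C4 and release the auxiliary; no bond to C4 is touched, so its configuration is kept.

**Step 7**
Reactants: 18 2-chloro-1,1-dimethoxyethane
Product: 20 methoxyacetylene (methoxyethyne), via sodium methoxyacetylide 19 (not isolated)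
Conditions: NaNH2 (3 equiv), liquid NH3, −33 °C; then cold saturated aqueous NaCl; distilled and kept cold (bp about 23 °C)
Reagents that add atoms: none
Why: Successive β-eliminations of HCl and methanol by NaNH2 give the sodium alkoxyacetylide, protonated on work-up (the established preparation of alkoxyacetylenes from chloroacetaldehyde acetals).

**Step 8**
Reactants: 17 (4S)-cyclobutenone; 20 methoxyacetylene
Product: 21 (4S)-4-[(E)-1-(3,4-dimethoxyphenyl)prop-1-en-2-yl]-4,5-dimethoxy-2-[(E)-prop-1-enyl]cyclohexa-2,5-dien-1-one
Conditions: Ni(cod)2 (10 mol %), PPh3 (20 mol %), toluene, 0 °C; 20 (3 equiv, cold solution) added slowly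
Reagents that add atoms: none
Why: Proposed new method: zerovalent nickel should insert into the strained acyl–C4 σ-bond of 17 (the bond that also opens thermally, here allylic and α-oxygenated) to give a nickelacyclopentenone in equilibrium with its η4-vinylketene form; the nucleophilic CH carbon of the ynol ether then bonds to the electrophilic acyl carbon by migratory insertion, which leaves nickel on the oxygen-bearing alkyne carbon, and C(sp2)–C(sp3) reductive elimination at C4 releases the dienone and the catalyst. The closest known reaction type is the Ni(cod)2-catalysed insertion of alkynes into the C1–C4 bond of cyclobutenones, which ends in phenols, together with the stereoretentive nickel-catalysed alkyne insertion next to the carbonyl of α-substituted four-membered ketones; new are the fully substituted C4 (no hydrogen to lose, so the product stays a cross-conjugated dienone), the ynol ether partner and the transfer of a stereocentre. The six-membered ring is closed as a formal [4+2] two-carbon ring expansion of the four-membered ring, by reductive elimination from a seven-membered nickelacycle and not by a thermal electrocyclisation. No stereocentre is created: C4 is carried over with retention, because oxidative addition and reductive elimination both take place on the face of C4 from which the acyl carbon departs (this holds for the σ-bound and for the η4-bound intermediate), so the alkyne carbon ends up where the carbonyl carbon was and (S)-17 gives (S)-21. The step needs (a) the orientation CH-to-acyl and C(OMe)-to-C4, secured by the polarisation of the ynol ether, (b) cleavage of C1–C4 and not C1–C2, secured by the sp3, allyl-stabilised character of C4, and (c) a rate at 0 °C that outruns the thermal 4π-opening/6π-closure of the 4-alkenylcyclobutenone and any η1–η3 slippage of nickel into the 4-alkenyl group that would erode the configuration.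

**Compound list**

1 | squaric acid (3,4-dihydroxycyclobut-3-ene-1,2-dione) | OC1=C(O)C(=O)C1=O | starting material
2 | (−)-menthol, (1R,2S,5R)-2-isopropyl-5-methylcyclohexan-1-ol | O[C@@H]1C[C@H](C)CC[C@H]1C(C)C | starting material
3 | 3,4-bis[(1R,2S,5R)-menthyloxy]cyclobut-3-ene-1,2-dione | O=C1C(=O)C(O[C@@H]2C[C@H](C)CC[C@H]2C(C)C)=C1O[C@@H]3C[C@H](C)CC[C@H]3C(C)C | intermediate
4 | (E)-1-bromoprop-1-ene | C/C=C/Br | starting material
5 | (E)-prop-1-enyllithium | C/C=C/[Li] | intermediate
6 | lithium 2,3-bis[(1R,2S,5R)-menthyloxy]-4-oxo-1-[(E)-prop-1-enyl]cyclobut-2-en-1-olate, both C1 epimers | [Li+].[O-]C1(/C=C/C)C(=O)C(O[C@@H]2C[C@H](C)CC[C@H]2C(C)C)=C1O[C@@H]3C[C@H](C)CC[C@H]3C(C)C | intermediate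
7 | 3-[(1R,2S,5R)-menthyloxy]-4-[(E)-prop-1-enyl]cyclobut-3-ene-1,2-dione | C/C=C/C1=C(O[C@@H]2C[C@H](C)CC[C@H]2C(C)C)C(=O)C1=O | intermediate
8 | 4-ethynyl-1,2-dimethoxybenzene | C#Cc1ccc(OC)c(OC)c1 | starting material
9 | lithium (3,4-dimethoxyphenyl)acetylide | [Li]C#Cc1ccc(OC)c(OC)c1 | intermediate
10 | 1,2-dimethoxy-4-(prop-1-yn-1-yl)benzene | CC#Cc1ccc(OC)c(OC)c1 | intermediate
11 | chloro[(E)-1-(3,4-dimethoxyphenyl)prop-1-en-2-yl]zirconocene (zirconium trans to aryl) | Cl[Zr](C1C=CC=C1)(C1C=CC=C1)/C(C)=C/c1ccc(OC)c(OC)c1 | intermediate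
12 | 4-[(E)-2-iodoprop-1-enyl]-1,2-dimethoxybenzene (iodine trans to aryl) | I/C(C)=C/c1ccc(OC)c(OC)c1 | intermediate
13 | [(Z)-1-(3,4-dimethoxyphenyl)prop-1-en-2-yl]lithium (lithium trans to aryl) | [Li]/C(C)=C/c1ccc(OC)c(OC)c1 | intermediate
14 | lithium 1-[(E)-1-(3,4-dimethoxyphenyl)prop-1-en-2-yl]-2-[(1R,2S,5R)-menthyloxy]-4-oxo-3-[(E)-prop-1-enyl]cyclobut-2-en-1-olate, both C1 epimers | C/C=C/C1=C(O[C@@H]2C[C@H](C)CC[C@H]2C(C)C)C([O-])(/C(C)=C/c3ccc(OC)c(OC)c3)C1=O.[Li+] | intermediate
15 | (4S)-4-[(E)-1-(3,4-dimethoxyphenyl)prop-1-en-2-yl]-4-methoxy-3-[(1R,2S,5R)-menthyloxy]-2-[(E)-prop-1-enyl]cyclobut-2-en-1-one | C/C=C/C1=C(O[C@@H]2C[C@H](C)CC[C@H]2C(C)C)[C@@](OC)(/C(C)=C/c3ccc(OC)c(OC)c3)C1=O | intermediate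
16 | (4R)-4-[(E)-1-(3,4-dimethoxyphenyl)prop-1-en-2-yl]-4-methoxy-3-[(1R,2S,5R)-menthyloxy]-2-[(E)-prop-1-enyl]cyclobut-2-en-1-ol, both C1 epimers (C4 spatially as in 15; the descriptor changes only through the priority rules) | C/C=C/C1=C(O[C@@H]2C[C@H](C)CC[C@H]2C(C)C)[C@@](OC)(/C(C)=C/c3ccc(OC)c(OC)c3)C1O | intermediate
17 | (4S)-4-[(E)-1-(3,4-dimethoxyphenyl)prop-1-en-2-yl]-4-methoxy-2-[(E)-prop-1-enyl]cyclobut-2-en-1-one | C/C=C/C1=C[C@](OC)(/C(C)=C/c2ccc(OC)c(OC)c2)C1=O | intermediate
18 | 2-chloro-1,1-dimethoxyethane | COC(CCl)OC | starting material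
19 | sodium methoxyacetylide | [Na+].[C-]#COC | intermediate
20 | methoxyacetylene (methoxyethyne) | C#COC | intermediate
21 | (4S)-4-[(E)-1-(3,4-dimethoxyphenyl)prop-1-en-2-yl]-4,5-dimethoxy-2-[(E)-prop-1-enyl]cyclohexa-2,5-dien-1-one | C/C=C/C1=C[C@](OC)(/C(C)=C/c2ccc(OC)c(OC)c2)C(OC)=CC1=O | target

**Step count and risks**

Total steps: 8. Longest linear sequence: 5 steps (1, 2, 5, 6, 8 from squaric acid; 3, 4, 5, 6, 8 from 8 is equally long).

Steps most likely to fail:

1. Step 8 (Proposed new method). The insertion may stall or go astray: oligomerisation of the volatile ynol ether on nickel, the reversed alkyne orientation, decarbonylation of the acylnickel intermediate, or loss of configuration through a free or slipped vinylketene. The fallback uses known chemistry, makes the racemate and resolves it; it sets out from 12 and returns at 21. Commercial α-asarone, (E)-1,2,4-trimethoxy-5-(prop-1-enyl)benzene, is oxidatively demethylated with (NH4)2Ce(NO3)6 in MeCN/H2O at 0 °C to 2-methoxy-5-[(E)-prop-1-enyl]cyclohexa-2,5-diene-1,4-dione F1. Alkenyllithium 13, made from 12 as in step 5, is added at −78 °C and should attack the carbonyl next to the methoxy-bearing carbon (the other carbonyl is a deactivated vinylogous ester) to give racemic 4-[(E)-1-(3,4-dimethoxyphenyl)prop-1-en-2-yl]-4-hydroxy-5-methoxy-2-[(E)-prop-1-enyl]cyclohexa-2,5-dien-1-one F2. O-Methylation (NaH, MeI, THF) gives racemic 4-[(E)-1-(3,4-dimethoxyphenyl)prop-1-en-2-yl]-4,5-dimethoxy-2-[(E)-prop-1-enyl]cyclohexa-2,5-dien-1-one F3, and preparative HPLC on a chiral stationary phase delivers 21.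

2. Step 5. Poor facial selectivity in the addition, together with co-elution of the two menthyl epimers, would cut the supply of the (4S) epimer; attack at the other carbonyl is a lesser risk. The fallback drops the auxiliary and resolves later; it sets out from 4 and 12 and returns at 17. Commercial diisopropyl squarate takes the place of 3: addition of 5 and acid treatment as in step 2 give 3-isopropoxy-4-[(E)-prop-1-enyl]cyclobut-3-ene-1,2-dione F4. Addition of 13 and MeOTf as in step 5 give racemic 4-[(E)-1-(3,4-dimethoxyphenyl)prop-1-en-2-yl]-3-isopropoxy-4-methoxy-2-[(E)-prop-1-enyl]cyclobut-2-en-1-one F5. Reduction and transposition as in step 6 give racemic 4-[(E)-1-(3,4-dimethoxyphenyl)prop-1-en-2-yl]-4-methoxy-2-[(E)-prop-1-enyl]cyclobut-2-en-1-one F6, which is resolved by preparative supercritical-fluid chromatography on a chiral stationary phase to give 17.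

3. Step 4. The hydrometalation may place zirconium on the aryl-bearing carbon, or stall on the internal alkyne, so that the regioisomeric iodide contaminates 12. The fallback changes the metal and the bond made first; it sets out from 10 and returns at 12. Copper-catalysed protoboration (B2pin2, CuCl, NaOt-Bu, P(p-tol)3, MeOH, THF, rt) adds H and boron syn with boron on the methyl-bearing carbon to give 2-[(Z)-1-(3,4-dimethoxyphenyl)prop-1-en-2-yl]-4,4,5,5-tetramethyl-1,3,2-dioxaborolane F7 (boron trans to aryl). Ipso-iododeboronation with retention (NaOH then I2, THF, 0 °C) gives 12.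

**Further compounds**

F1 | step 8 | 2-methoxy-5-[(E)-prop-1-enyl]cyclohexa-2,5-diene-1,4-dione | C/C=C/C1=CC(=O)C(OC)=CC1=O
F2 | step 8 | racemic 4-[(E)-1-(3,4-dimethoxyphenyl)prop-1-en-2-yl]-4-hydroxy-5-methoxy-2-[(E)-prop-1-enyl]cyclohexa-2,5-dien-1-one | C/C=C/C1=CC(O)(/C(C)=C/c2ccc(OC)c(OC)c2)C(OC)=CC1=O
F3 | step 8 | racemic 4-[(E)-1-(3,4-dimethoxyphenyl)prop-1-en-2-yl]-4,5-dimethoxy-2-[(E)-prop-1-enyl]cyclohexa-2,5-dien-1-one | C/C=C/C1=CC(OC)(/C(C)=C/c2ccc(OC)c(OC)c2)C(OC)=CC1=O
F4 | step 5 | 3-isopropoxy-4-[(E)-prop-1-enyl]cyclobut-3-ene-1,2-dione | C/C=C/C1=C(OC(C)C)C(=O)C1=O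
F5 | step 5 | racemic 4-[(E)-1-(3,4-dimethoxyphenyl)prop-1-en-2-yl]-3-isopropoxy-4-methoxy-2-[(E)-prop-1-enyl]cyclobut-2-en-1-one | C/C=C/C1=C(OC(C)C)C(OC)(/C(C)=C/c2ccc(OC)c(OC)c2)C1=O
F6 | step 5 | racemic 4-[(E)-1-(3,4-dimethoxyphenyl)prop-1-en-2-yl]-4-methoxy-2-[(E)-prop-1-enyl]cyclobut-2-en-1-one | C/C=C/C1=CC(OC)(/C(C)=C/c2ccc(OC)c(OC)c2)C1=O
F7 | step 4 | 2-[(Z)-1-(3,4-dimethoxyphenyl)prop-1-en-2-yl]-4,4,5,5-tetramethyl-1,3,2-dioxaborolane | CC1(C)OB(OC1(C)C)/C(C)=C/c1ccc(OC)c(OC)c1
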